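Retrosynthetic overview
1. The benzylic C–O aryl ether is made last, from the (R)-carbinol 14 and the 7-OH of (2S)-pinocembrin 15, with inversion (Mitsunobu).
2. Removing lactone oxygen O1 (retro-Baeyer–Villiger) turns the furo[3,2-b]furan-2-one into the 2-oxabicyclo[3.2.0]heptan-6-one 12.
3. A retro-[2+2] cuts the ring-fusion bond C3a–C6a together with C2–C3. This opens 12 to the acyclic γ-vinyloxy amide 8, which reacts as keteniminium plus vinyl ether.
4. Enabling feature: fusion carbon C3a carries the oxolane oxygen O4 and the lactone CH2 (C3), so O4–C3a=C3 is a vinyl ether whose cation-stabilised carbon is the fusion site. Fusion carbon C6a carries O1–C2(=O), so without O1 it is the α-carbon of a C6a=C2 heterocumulene, and the polarities match.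
5. Amide 8 comes from erythro epoxy alcohol 2 by silylation, opening with the N,N-dimethylacetamide enolate and O-vinylation. Ring order: oxolane and cyclobutanone together (step 5), then γ-lactone (step 6); the flavanone rings are bought.

Key step: step 5

Assumption: (2S)-pinocembrin 15 is bought as the natural single enantiomer. Bicyclic lactone locants follow O1, C2 (C=O), C3, C3a, O4, C5, C6, C6a.

Step 1
Reactants: 1 rac-1-phenylprop-2-en-1-ol
Product: 2 (R)-[(2S)-oxiran-2-yl](phenyl)methanol
Conditions: Ti(OiPr)4 (0.15 equiv), D-(−)-diisopropyl tartrate (0.18 equiv), t-BuOOH (0.45 equiv), 4 Å molecular sieves, CH2Cl2, −20 °C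
Reagents that add atoms: tert-butyl hydroperoxide, CC(C)(C)OO
Why: In this Sharpless asymmetric epoxidation run as a kinetic resolution, the D-(−)-tartrate catalyst should epoxidise only the (S)-alcohol quickly and on the alkene face that gives the erythro epoxy alcohol, so the tartrate fixes both the (R)-carbinol and the (S)-oxirane centre while the (R)-alcohol stays behind.

Step 2
Reactants: 2 (R)-[(2S)-oxiran-2-yl](phenyl)methanol
Product: 3 tert-butyl(dimethyl){(R)-[(2S)-oxiran-2-yl](phenyl)methoxy}silane
Conditions: TBSCl, imidazole, DMF, rt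
Reagents that add atoms: tert-butyldimethylsilyl chloride, CC(C)(C)[Si](C)(C)Cl
Why: Standard silyl ether formation without a free alkoxide avoids Payne rearrangement, touches no stereocentre and masks the carbinol for steps 3 to 6.

Step 3
Reactants: 4 N,N-dimethylacetamide (slight excess over the base); 3 tert-butyl(dimethyl){(R)-[(2S)-oxiran-2-yl](phenyl)methoxy}silane
Product: 6 (4S,5R)-5-(tert-butyldimethylsilyloxy)-4-hydroxy-N,N-dimethyl-5-phenylpentanamide, via lithium enolate 5 (not isolated)
Conditions: LiN(i-Pr)2, THF, −78 °C; then 3, −78 °C to rt; H2O quench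
Reagents that add atoms: lithium diisopropylamide, [Li]N(C(C)C)C(C)C (lithium of 5 only)
Why: SN2 opening of a terminal epoxide by a tertiary-amide lithium enolate takes place at the unsubstituted carbon, leaves both stereocentres untouched and gives a γ-hydroxy amide that should stay open-chain under basic conditions.

Step 4
Reactants: 6 (4S,5R)-5-(tert-butyldimethylsilyloxy)-4-hydroxy-N,N-dimethyl-5-phenylpentanamide; 7 butyl vinyl ether
Product: 8 (4S,5R)-5-(tert-butyldimethylsilyloxy)-4-(ethenyloxy)-N,N-dimethyl-5-phenylpentanamide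
Conditions: Pd(OCOCF3)2 (5 mol %), 4,7-diphenyl-1,10-phenanthroline (5 mol %), Et3N, 7 as solvent, 75 °C
Reagents that add atoms: none
Why: Palladium-catalysed transfer vinylation (transetherification) of a secondary alcohol is driven by the excess of 7 and does not break the carbinol C–O bond, so the configuration is retained.

Step 5
Reactants: 8 (4S,5R)-5-(tert-butyldimethylsilyloxy)-4-(ethenyloxy)-N,N-dimethyl-5-phenylpentanamide
Product: 12 (1R,3S,5R)-3-[(R)-(tert-butyldimethylsilyloxy)(phenyl)methyl]-2-oxabicyclo[3.2.0]heptan-6-one, via O-triflyliminium triflate 9 (not isolated), via keteniminium triflate 10 (not isolated), via cyclobutaniminium triflate 11 (not isolated)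
Conditions: Tf2O, 2,6-di-tert-butyl-4-methylpyridine, ClCH2CH2Cl (0.01 M), −25 °C to 40 °C; then aq NaHCO3, rt
Reagents that add atoms: trifluoromethanesulfonic anhydride, O=S(=O)(OS(=O)(=O)C(F)(F)F)C(F)(F)F (triflyl group and counter-ions of 9 to 11 only); water, O (carbonyl oxygen of 12)
Why: Proposed new method: Tf2O converts the amide into 9 and the hindered pyridine removes the α-proton to give keteniminium 10, whose central carbon is attacked by the nucleophilic CH2 terminus of the vinyl ether while the enamine-like α-carbon captures the oxygen-stabilised internal carbon (asynchronous [2+2]), and water then releases ketone 12 from iminium 11. The closest known reaction types are the intramolecular keteniminium–olefin [2+2] cycloaddition of ω-alkenyl amides and the [2+2] of ketenes with enol ethers to 3-alkoxycyclobutanones; what is new is a vinyl ether tethered through its own oxygen as the olefin partner. The oxolane ring closes through the new C1–C5 bond (the later C3a–C6a fusion bond) in a mode that is 5-exo at both π-systems, and the four-membered ring closes through the C6–C7 bond of the same cycloaddition. C1 and C5 must come out cis because the addition is suprafacial on the vinyl ether and a trans 4/5 fusion is out of reach; their sense is set by the existing C4 stereocentre of 8, because both carbons of the nascent cyclobutane are forced pseudo-axial on one face of the oxolane envelope, so the bulky silyloxybenzyl group can be pseudo-equatorial only on the opposite (exo) face, and reversible closure of the donor–acceptor iminium 11 should favour the same isomer. The fused rather than bridged regiochemistry is secured by the oxygen on the internal alkene carbon, which localises the positive charge there. Chemoselectivity rests on the amide oxygen being the best nucleophile for Tf2O, on the silylated carbinol, on attack of the weakly basic vinyl ether oxygen at 10 being a reversible dead end, and on high dilution.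

Step 6
Reactants: 12 (1R,3S,5R)-3-[(R)-(tert-butyldimethylsilyloxy)(phenyl)methyl]-2-oxabicyclo[3.2.0]heptan-6-one
Product: 13 (3aR,5S,6aR)-5-[(R)-(tert-butyldimethylsilyloxy)(phenyl)methyl]tetrahydrofuro[3,2-b]furan-2(3H)-one
Conditions: m-CPBA, CH2Cl2, 0 °C to rt
Reagents that add atoms: 3-chloroperoxybenzoic acid, O=C(OO)c1cccc(Cl)c1
Why: In this Baeyer–Villiger oxidation of a strained bicyclo[3.2.0]heptan-6-one the bridgehead methine C5 should migrate rather than the CH2 (C7, further deactivated by the β-oxygen) and with retention, which places the lactone oxygen on C6a and keeps the cis fusion.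

Step 7
Reactants: 13 (3aR,5S,6aR)-5-[(R)-(tert-butyldimethylsilyloxy)(phenyl)methyl]tetrahydrofuro[3,2-b]furan-2(3H)-one
Product: 14 (3aR,5S,6aR)-5-[(R)-hydroxy(phenyl)methyl]tetrahydrofuro[3,2-b]furan-2(3H)-one
Conditions: HF·pyridine, THF, 0 °C to rt
Reagents that add atoms: none
Why: Fluoride-mediated desilylation in a slightly acidic medium spares the base-sensitive β-alkoxy lactone and touches no stereocentre.

Step 8
Reactants: 14 (3aR,5S,6aR)-5-[(R)-hydroxy(phenyl)methyl]tetrahydrofuro[3,2-b]furan-2(3H)-one; 15 (2S)-pinocembrin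
Product: 16 CNP0152032.1 (the target)
Conditions: PPh3, DIAD, THF, 0 °C to rt
Reagents that add atoms: none
Why: In this Mitsunobu etherification the acidic free 7-OH of 15 (the 5-OH is tied up in a hydrogen bond to the C4 carbonyl) should displace the activated benzylic oxygen by SN2 with inversion from (R) to (S), since the neighbouring C–O bond disfavours ionisation and the near-neutral medium preserves C2 of the flavanone.

Compound list
1 | rac-1-phenylprop-2-en-1-ol | C=CC(O)c1ccccc1 | starting material
2 | (R)-[(2S)-oxiran-2-yl](phenyl)methanol | O[C@H](c1ccccc1)[C@@H]1CO1 | intermediate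
3 | tert-butyl(dimethyl){(R)-[(2S)-oxiran-2-yl](phenyl)methoxy}silane | CC(C)(C)[Si](C)(C)O[C@H](c1ccccc1)[C@@H]1CO1 | intermediate
4 | N,N-dimethylacetamide | CC(=O)N(C)C | starting material
5 | lithium enolate of N,N-dimethylacetamide | C=C(O[Li])N(C)C | intermediate
6 | (4S,5R)-5-(tert-butyldimethylsilyloxy)-4-hydroxy-N,N-dimethyl-5-phenylpentanamide | CN(C)C(=O)CC[C@H](O)[C@H](O[Si](C)(C)C(C)(C)C)c1ccccc1 | intermediate
7 | butyl vinyl ether | C=COCCCC | starting material
8 | (4S,5R)-5-(tert-butyldimethylsilyloxy)-4-(ethenyloxy)-N,N-dimethyl-5-phenylpentanamide | CN(C)C(=O)CC[C@H](OC=C)[C@H](O[Si](C)(C)C(C)(C)C)c1ccccc1 | intermediate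
9 | O-triflyliminium triflate of 8 (configuration as in 8) | C[N+](C)=C(OS(=O)(=O)C(F)(F)F)CC[C@H](OC=C)[C@H](O[Si](C)(C)C(C)(C)C)c1ccccc1.[O-]S(=O)(=O)C(F)(F)F | intermediate
10 | N,N-dimethylketeniminium triflate derived from 8 (configuration as in 8) | C[N+](C)=C=CC[C@H](OC=C)[C@H](O[Si](C)(C)C(C)(C)C)c1ccccc1.[O-]S(=O)(=O)C(F)(F)F | intermediate
11 | N,N-dimethyliminium triflate of ketone 12 (configuration as in 12) | C[N+](C)=C1C[C@H]2O[C@H]([C@H](O[Si](C)(C)C(C)(C)C)c3ccccc3)C[C@@H]12.[O-]S(=O)(=O)C(F)(F)F | intermediate
12 | (1R,3S,5R)-3-[(R)-(tert-butyldimethylsilyloxy)(phenyl)methyl]-2-oxabicyclo[3.2.0]heptan-6-one (cis-fused, side chain exo) | O=C1C[C@H]2O[C@H]([C@H](O[Si](C)(C)C(C)(C)C)c3ccccc3)C[C@@H]12 | intermediate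
13 | (3aR,5S,6aR)-5-[(R)-(tert-butyldimethylsilyloxy)(phenyl)methyl]tetrahydrofuro[3,2-b]furan-2(3H)-one | O=C1C[C@H]2O[C@H]([C@H](O[Si](C)(C)C(C)(C)C)c3ccccc3)C[C@H]2O1 | intermediate
14 | (3aR,5S,6aR)-5-[(R)-hydroxy(phenyl)methyl]tetrahydrofuro[3,2-b]furan-2(3H)-one | O=C1C[C@H]2O[C@H]([C@H](O)c3ccccc3)C[C@H]2O1 | intermediate
15 | (2S)-pinocembrin, (2S)-5,7-dihydroxy-2-phenylchroman-4-one | Oc1cc(O)c2c(c1)O[C@H](c1ccccc1)CC2=O | starting material
16 | CNP0152032.1, (2S)-5-hydroxy-7-{(S)-[(3aR,5S,6aR)-2-oxohexahydrofuro[3,2-b]furan-5-yl](phenyl)methoxy}-2-phenylchroman-4-one | O=C1C[C@H]2O[C@H]([C@@H](Oc3cc(O)c4c(c3)O[C@H](c3ccccc3)CC4=O)c3ccccc3)C[C@H]2O1 | target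

Total step count: 8. Longest linear sequence: 8 steps (1 to 16).

Steps most likely to fail

1. Step 5.
- What may go wrong: proton loss from the cationic intermediate before the second C–C bond forms, cationic oligomerisation of the vinyl ether, or too weak a facial bias from the side chain.
- Fallback (known chemistry only), setting out from 6 and coming back at 12. Acid-catalysed lactonisation of 6 (PPTS, toluene, 80 °C) should give (S)-5-[(R)-(tert-butyldimethylsilyloxy)(phenyl)methyl]dihydrofuran-2(3H)-one F1. Reduction with i-Bu2AlH (CH2Cl2, −78 °C) should give (5S)-5-[(R)-(tert-butyldimethylsilyloxy)(phenyl)methyl]oxolan-2-ol F2 as an anomer mixture. Mesylation with elimination (MsCl, Et3N, CH2Cl2, reflux) should give (S)-2-[(R)-(tert-butyldimethylsilyloxy)(phenyl)methyl]-2,3-dihydrofuran F3. The classical intermolecular [2+2] of this cyclic enol ether with dichloroketene (Cl3CCOCl, zinc-copper couple, Et2O/DME) should occur on the face anti to the side chain, with the carbonyl carbon bonding to the β-carbon. That gives (1S,3S,5R)-7,7-dichloro-3-[(R)-(tert-butyldimethylsilyloxy)(phenyl)methyl]-2-oxabicyclo[3.2.0]heptan-6-one F4. Reductive dechlorination (Zn, AcOH, rt) then leads to 12.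

2. Step 8.
- What may go wrong: sluggish activation of the hindered carbinol, partial ionisation that erodes the inversion, or alkylation at the wrong phenol.
- Fallback, setting out from 14 and coming back at 16. Activation and displacement are separated. Sulfonylation (MsCl, Et3N, CH2Cl2, −20 °C) should give (R)-[(3aR,5S,6aR)-2-oxohexahydrofuro[3,2-b]furan-5-yl](phenyl)methyl methanesulfonate F5. This is displaced with inversion by the 7-phenoxide of 15, made with one equivalent of Cs2CO3 (DMF, 0 °C to rt). Only the acidic 7-OH is ionised that way, and the flavanone ring stays closed.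

3. Step 4.
- What may go wrong: slow vinyl transfer to the hindered carbinol, so that lactonisation of the hydroxy amide takes over at 75 °C.
- Fallback, setting out from 6 and coming back at 8. Acid-catalysed addition of 6 to ethyl vinyl ether (PPTS, CH2Cl2, rt) should give (4S,5R)-5-(tert-butyldimethylsilyloxy)-4-(1-ethoxyethoxy)-N,N-dimethyl-5-phenylpentanamide F6 as an acetal epimer mixture. Silyl-triflate-induced acetal elimination (TMSOTf, Et3N, CH2Cl2, 0 °C) should then expel the less hindered ethoxy group and give 8.

Further compounds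
F1 | step 5 | (S)-5-[(R)-(tert-butyldimethylsilyloxy)(phenyl)methyl]dihydrofuran-2(3H)-one | O=C1CC[C@@H]([C@H](O[Si](C)(C)C(C)(C)C)c2ccccc2)O1
F2 | step 5 | (5S)-5-[(R)-(tert-butyldimethylsilyloxy)(phenyl)methyl]oxolan-2-ol | OC1CC[C@@H]([C@H](O[Si](C)(C)C(C)(C)C)c2ccccc2)O1
F3 | step 5 | (S)-2-[(R)-(tert-butyldimethylsilyloxy)(phenyl)methyl]-2,3-dihydrofuran | C1=CC[C@@H]([C@H](O[Si](C)(C)C(C)(C)C)c2ccccc2)O1
F4 | step 5 | (1S,3S,5R)-7,7-dichloro-3-[(R)-(tert-butyldimethylsilyloxy)(phenyl)methyl]-2-oxabicyclo[3.2.0]heptan-6-one | O=C1C(Cl)(Cl)[C@H]2O[C@H]([C@H](O[Si](C)(C)C(C)(C)C)c3ccccc3)C[C@@H]12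
F5 | step 8 | (R)-[(3aR,5S,6aR)-2-oxohexahydrofuro[3,2-b]furan-5-yl](phenyl)methyl methanesulfonate | O=C1C[C@H]2O[C@H]([C@H](OS(C)(=O)=O)c3ccccc3)C[C@H]2O1
F6 | step 4 | (4S,5R)-5-(tert-butyldimethylsilyloxy)-4-(1-ethoxyethoxy)-N,N-dimethyl-5-phenylpentanamide | CN(C)C(=O)CC[C@H](OC(C)OCC)[C@H](O[Si](C)(C)C(C)(C)C)c1ccccc1
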